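## Retrosynthetic overview
1. The enal is installed last, by Heck vinylation of a ring A aryl bromide with acrolein diethyl acetal. The acid work-up also removes the two MOM groups of ring C.
2. The C9 CH2OH comes from a vinyl group by ozonolysis/NaBH4. The vinyl group keeps the primary OH masked during ring closure.
3. The dioxane ring (ring B) is the only ring formed; rings A and C are bought. It is closed by Cu-catalysed O-arylation of the C7 alcohol onto an ortho-iodide with retention, so the syn alcohol gives the trans ring.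
4. The key C7–C8 bond joins the ring C aldehyde carbon to the oxygen-bearing carbon of a ring A aryloxyallene. Hydroboration with (dIpc)2BH turns that carbon from acceptor into donor (an α-aryloxyallyl anion equivalent, acrolein C1 with inverted polarity). Both stereocentres and the 8-O-4' ether arrive in this one step.
5. The allene comes from 4-bromoguaiacol (iodination, then propargylation/isomerisation). The aldehyde comes from 5-hydroxyvanillin (MOM protection).

Assumption: crystalline (−)-diisopinocampheylborane, made from (+)-α-pinene, and 5-hydroxyvanillin are bought and count as starting materials.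

The target is the trans (2R,3R) benzodioxane. C7 is the aryl-bearing carbon and C8 is the CH2OH-bearing carbon.

## Route

Step 1
Reactants: 1 3,4-dihydroxy-5-methoxybenzaldehyde (5-hydroxyvanillin)
Product: 2 3-methoxy-4,5-bis(methoxymethoxy)benzaldehyde
Conditions: MOMCl (2.6 equiv), i-Pr2NEt (3 equiv), CH2Cl2, 0 °C → rt
Reagents that add atoms: chloromethyl methyl ether, COCCl
Why: Williamson-type O-alkylation of both phenols gives base-, borane- and ozone-stable acetals that fall only in the final aqueous acid; no stereocentre is involved.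

Step 2
Reactants: 3 4-bromo-2-methoxyphenol
Product: 4 4-bromo-2-iodo-6-methoxyphenol
Conditions: NIS (1.05 equiv), TsOH·H2O (10 mol%), MeCN, 0 °C → rt
Reagents that add atoms: N-iodosuccinimide, O=C1CCC(=O)N1I
Why: In this electrophilic aromatic iodination the free OH directs to its only open ortho position (para is blocked by Br), which places iodine for the ring closure and leaves bromine for the Heck step.

Step 3
Reactants: 4 4-bromo-2-iodo-6-methoxyphenol; 5 propargyl bromide
Product: 7 5-bromo-1-iodo-3-methoxy-2-(propa-1,2-dien-1-yloxy)benzene, via propargyl ether 6 (not isolated)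
Conditions: t-BuOK (1.05 equiv), THF–DMF 4:1, 0 °C; 5 (1.0 equiv), rt; then t-BuOK (0.4 equiv), rt; filtration through basic alumina
Reagents that add atoms: none
Why: Williamson ether synthesis is followed in the same flask by base-catalysed propargyl-to-allene prototropic isomerisation, which stops at the oxygen-conjugated allene, and both ortho positions are blocked so no Claisen pathway is open.

Step 4
Reactants: 7 5-bromo-1-iodo-3-methoxy-2-(propa-1,2-dien-1-yloxy)benzene; 8 (−)-diisopinocampheylborane, (dIpc)2BH; 2 3-methoxy-4,5-bis(methoxymethoxy)benzaldehyde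
Product: 11 (1R,2R)-2-(4-bromo-2-iodo-6-methoxyphenoxy)-1-[3-methoxy-4,5-bis(methoxymethoxy)phenyl]but-3-en-1-ol, via Z-allylborane 9 (not isolated), via borinate ester 10 (not isolated)
Conditions: 8 (1.0 equiv), 7 (1.1 equiv), Et2O, −25 → 0 °C until 8 has dissolved; 2 (0.85 equiv), −78 °C, 12 h; then 3 M NaOH, 30% H2O2, 0 °C → rt
Reagents that add atoms: none
Why: Proposed new method: kinetic four-centre hydroboration of the unhindered terminal C=C of 7, from the side away from the bulky aryloxy group, should put boron on CH2 and give the (Z)-γ-aryloxyallylborane 9, whose oxygen-bearing carbon (normally an acceptor) is now the nucleophile; 9 then adds to the Si face of 2 through the chair Zimmerman–Traxler transition state of a Brown (Z)-γ-alkoxyallylboration, setting C7 (R) and C8 (R) syn in one event; the closest known reaction types are Brown alkoxyallylboration with lithiated allyl aryl ethers and allene hydroboration–allylboration with Ipc2BH.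

Step 5
Reactants: 11 (1R,2R)-2-(4-bromo-2-iodo-6-methoxyphenoxy)-1-[3-methoxy-4,5-bis(methoxymethoxy)phenyl]but-3-en-1-ol
Product: 12 (2R,3R)-7-bromo-5-methoxy-2-[3-methoxy-4,5-bis(methoxymethoxy)phenyl]-3-vinyl-2,3-dihydro-1,4-benzodioxine
Conditions: CuI (10 mol%), 3,4,7,8-tetramethyl-1,10-phenanthroline (20 mol%), Cs2CO3 (1.5 equiv), toluene, 90 °C, argon
Reagents that add atoms: none
Why: In this intramolecular Ullmann-type O-arylation the C7 oxygen is the nucleophile, so both stereocentres are retained and the syn adduct maps onto the trans ring; iodide reacts before bromide, and copper, unlike zerovalent palladium, does not trigger Heck cyclisation onto the vinyl group.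

Step 6
Reactants: 12 (2R,3R)-7-bromo-5-methoxy-2-[3-methoxy-4,5-bis(methoxymethoxy)phenyl]-3-vinyl-2,3-dihydro-1,4-benzodioxine
Product: 14 [(2R,3R)-7-bromo-5-methoxy-2-[3-methoxy-4,5-bis(methoxymethoxy)phenyl]-2,3-dihydro-1,4-benzodioxin-3-yl]methanol, via aldehyde 13 (not isolated)
Conditions: O3, CH2Cl2–MeOH 4:1, −78 °C (Sudan Red 7B end point); then NaBH4, −78 → 0 °C
Reagents that add atoms: ozone, [O-][O+]=O
Why: Ozonolysis with reductive work-up removes the terminal CH2 much faster than ozone attacks the arenes, and immediate cold hydride reduction keeps the α-aryloxy aldehyde 13 from epimerising, so C7 and C8 stay untouched.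

Step 7
Reactants: 14 [(2R,3R)-7-bromo-5-methoxy-2-[3-methoxy-4,5-bis(methoxymethoxy)phenyl]-2,3-dihydro-1,4-benzodioxin-3-yl]methanol; 15 acrolein diethyl acetal
Product: 18 (E)-3-[(2R,3R)-2-(3,4-dihydroxy-5-methoxyphenyl)-3-(hydroxymethyl)-5-methoxy-2,3-dihydro-1,4-benzodioxin-7-yl]prop-2-enal, via enal diethyl acetal 16 (not isolated), via bis-MOM enal 17 (not isolated)
Conditions: Pd(OAc)2 (3 mol%), n-Bu4NOAc, K2CO3, KCl, DMF, 90 °C; then 3 M aq HCl, THF, 45 °C, argon
Reagents that add atoms: water, O
Why: The Mizoroki–Heck reaction under phase-transfer (Jeffery-type) conditions gives the E alkene by syn insertion and syn β-hydride elimination, and the acid work-up that unmasks the aldehyde is extended to hydrolyse the two aryl MOM acetals, conditions under which benzodioxane C–O bonds and both stereocentres are stable.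

## Compound list
1 | 3,4-dihydroxy-5-methoxybenzaldehyde (5-hydroxyvanillin) | COc1cc(C=O)cc(O)c1O | starting material
2 | 3-methoxy-4,5-bis(methoxymethoxy)benzaldehyde | COCOc1cc(C=O)cc(OC)c1OCOC | intermediate
3 | 4-bromo-2-methoxyphenol | COc1cc(Br)ccc1O | starting material
4 | 4-bromo-2-iodo-6-methoxyphenol | COc1cc(Br)cc(I)c1O | intermediate
5 | propargyl bromide (3-bromoprop-1-yne) | C#CCBr | starting material
6 | 5-bromo-1-iodo-3-methoxy-2-(prop-2-yn-1-yloxy)benzene | COc1cc(Br)cc(I)c1OCC#C | intermediate
7 | 5-bromo-1-iodo-3-methoxy-2-(propa-1,2-dien-1-yloxy)benzene | COc1cc(Br)cc(I)c1OC=C=C | intermediate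
8 | (−)-diisopinocampheylborane, (dIpc)2BH, from two (+)-α-pinene units; B on C3, trans to the C2 methyl and anti to the CMe2 bridge | B([C@@H]1C[C@@H]2C[C@H]([C@H]1C)C2(C)C)[C@@H]1C[C@@H]2C[C@H]([C@H]1C)C2(C)C | starting material
9 | [(Z)-3-(4-bromo-2-iodo-6-methoxyphenoxy)allyl]bis(d-isopinocampheyl)borane | COc1cc(Br)cc(I)c1O/C=C\CB([C@@H]1C[C@@H]2C[C@H]([C@H]1C)C2(C)C)[C@@H]1C[C@@H]2C[C@H]([C@H]1C)C2(C)C | intermediate
10 | bis(d-isopinocampheyl)borinic ester of alcohol 11 (O–B bond at the C7 oxygen) | COCOc1cc(cc(OC)c1OCOC)[C@@H](OB([C@@H]2C[C@@H]3C[C@H]([C@H]2C)C3(C)C)[C@@H]2C[C@@H]3C[C@H]([C@H]2C)C3(C)C)[C@H](Oc1c(I)cc(Br)cc1OC)C=C | intermediate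
11 | (1R,2R)-2-(4-bromo-2-iodo-6-methoxyphenoxy)-1-[3-methoxy-4,5-bis(methoxymethoxy)phenyl]but-3-en-1-ol (syn) | COCOc1cc(cc(OC)c1OCOC)[C@@H](O)[C@H](Oc1c(I)cc(Br)cc1OC)C=C | intermediate
12 | (2R,3R)-7-bromo-5-methoxy-2-[3-methoxy-4,5-bis(methoxymethoxy)phenyl]-3-vinyl-2,3-dihydro-1,4-benzodioxine (trans) | COc1cc([C@H]2Oc3cc(Br)cc(OC)c3O[C@@H]2C=C)cc(OCOC)c1OCOC | intermediate
13 | (2R,3S)-7-bromo-5-methoxy-2-[3-methoxy-4,5-bis(methoxymethoxy)phenyl]-2,3-dihydro-1,4-benzodioxine-3-carbaldehyde (same spatial arrangement, trans; the descriptor changes only by CIP priority) | COc1cc([C@H]2Oc3cc(Br)cc(OC)c3O[C@@H]2C=O)cc(OCOC)c1OCOC | intermediate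
14 | [(2R,3R)-7-bromo-5-methoxy-2-[3-methoxy-4,5-bis(methoxymethoxy)phenyl]-2,3-dihydro-1,4-benzodioxin-3-yl]methanol | COc1cc([C@H]2Oc3cc(Br)cc(OC)c3O[C@@H]2CO)cc(OCOC)c1OCOC | intermediate
15 | acrolein diethyl acetal (3,3-diethoxyprop-1-ene) | C=CC(OCC)OCC | starting material
16 | [(2R,3R)-7-[(E)-3,3-diethoxyprop-1-enyl]-5-methoxy-2-[3-methoxy-4,5-bis(methoxymethoxy)phenyl]-2,3-dihydro-1,4-benzodioxin-3-yl]methanol | COc1cc([C@H]2Oc3cc(/C=C/C(OCC)OCC)cc(OC)c3O[C@@H]2CO)cc(OCOC)c1OCOC | intermediate
17 | (E)-3-[(2R,3R)-3-(hydroxymethyl)-5-methoxy-2-[3-methoxy-4,5-bis(methoxymethoxy)phenyl]-2,3-dihydro-1,4-benzodioxin-7-yl]prop-2-enal | COc1cc([C@H]2Oc3cc(/C=C/C=O)cc(OC)c3O[C@@H]2CO)cc(OCOC)c1OCOC | intermediate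
18 | (E)-3-[(2R,3R)-2-(3,4-dihydroxy-5-methoxyphenyl)-3-(hydroxymethyl)-5-methoxy-2,3-dihydro-1,4-benzodioxin-7-yl]prop-2-enal (CNP0103768.1) | COc1cc([C@H]2Oc3cc(/C=C/C=O)cc(OC)c3O[C@@H]2CO)cc(O)c1O | target

## Step count and risks
Total step count: 7.
Longest linear sequence: 6 steps (3 → 4 → 7 → 11 → 12 → 14 → 18).

**Most likely to fail, first: step 4.**
- Boron may go to the central allene carbon, followed by loss of aryloxide.
- The Z-borane may drift to E by a 1,3-borotropic shift, which would give the anti adduct and a cis ring.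

The fallback sets out from 7 and 2 and comes back at 11. The nucleophile is made by a different mechanism, as an isolable reagent. Copper hydride catalysed hydroboration of 7 uses pinacolborane (CuCl, 4,5-bis(diphenylphosphino)-9,9-dimethylxanthene, catalytic t-BuOK, THF, rt). It proceeds by hydrocupration of the terminal C=C and then exchange with the B–H bond. This gives (Z)-3-(4-bromo-2-iodo-6-methoxyphenoxy)allylboronic acid pinacol ester F1, which does not isomerise and can be checked for Z purity. Asymmetry then comes from a catalyst instead of the borane. F1 and 2 are combined with (S)-3,3'-bis(2,4,6-triisopropylphenyl)-1,1'-binaphthyl-2,2'-diyl hydrogen phosphate (5 mol%) in toluene at −30 °C. The S acid is chosen for Si-face attack, and its sense of induction should be confirmed on a test run. Aqueous work-up gives 11.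

**Second: step 5.**
- The C7 alkoxide may displace the allylic aryloxide at C8 (vinyl epoxide formation, ether cleavage or regiochemical scrambling) before copper closes the ring.
- The hindered secondary benzylic alcohol may couple slowly.

The fallback sets out from 11 and comes back at 14. The order of events is changed so that no alkene and no allylic C–O bond is present at ring closure.
- Ozonolysis/NaBH4 of 11 gives (1R,2R)-2-(4-bromo-2-iodo-6-methoxyphenoxy)-1-[3-methoxy-4,5-bis(methoxymethoxy)phenyl]propane-1,3-diol F2.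
- TBSCl and imidazole in CH2Cl2 at 0 °C silylate only the primary OH. This gives (1R,2R)-2-(4-bromo-2-iodo-6-methoxyphenoxy)-3-(tert-butyldimethylsilyloxy)-1-[3-methoxy-4,5-bis(methoxymethoxy)phenyl]propan-1-ol F3.
- Palladium-catalysed C–O coupling at the iodide (Pd(OAc)2, 2-di-tert-butylphosphino-2',4',6'-triisopropylbiphenyl, Cs2CO3, toluene, 70 °C) proceeds with retention at C7. It gives (2R,3R)-7-bromo-3-[(tert-butyldimethylsilyloxy)methyl]-5-methoxy-2-[3-methoxy-4,5-bis(methoxymethoxy)phenyl]-2,3-dihydro-1,4-benzodioxine F4.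
- n-Bu4NF in THF then gives 14.

**Third: step 7.**
- The electron-rich bromide may be sluggish.
- β-Hydride elimination toward the acetal carbon gives the propanoate ester instead of the enal.
- The free catechol may oxidise next to palladium residues in the one-pot acid stage.

The fallback sets out from 14 and comes back at 17. The side chain is built by carbonyl olefination instead of cross-coupling. Treatment of 14 with n-BuLi (2.2 equiv) in THF at −78 °C and then DMF gives (2R,3R)-3-(hydroxymethyl)-5-methoxy-2-[3-methoxy-4,5-bis(methoxymethoxy)phenyl]-2,3-dihydro-1,4-benzodioxine-7-carbaldehyde F5. Wittig reaction with (triphenylphosphoranylidene)acetaldehyde in toluene at 80 °C gives 17, which is isolated free of metal. A separate treatment of 17 with 3 M aq HCl in THF at 45 °C gives 18.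

## Further compounds
F1 | step 4 | (Z)-3-(4-bromo-2-iodo-6-methoxyphenoxy)allylboronic acid pinacol ester | COc1cc(Br)cc(I)c1O/C=C\CB1OC(C)(C)C(C)(C)O1
F2 | step 5 | (1R,2R)-2-(4-bromo-2-iodo-6-methoxyphenoxy)-1-[3-methoxy-4,5-bis(methoxymethoxy)phenyl]propane-1,3-diol | COCOc1cc(cc(OC)c1OCOC)[C@@H](O)[C@H](Oc1c(I)cc(Br)cc1OC)CO
F3 | step 5 | (1R,2R)-2-(4-bromo-2-iodo-6-methoxyphenoxy)-3-(tert-butyldimethylsilyloxy)-1-[3-methoxy-4,5-bis(methoxymethoxy)phenyl]propan-1-ol | COCOc1cc(cc(OC)c1OCOC)[C@@H](O)[C@H](Oc1c(I)cc(Br)cc1OC)CO[Si](C)(C)C(C)(C)C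
F4 | step 5 | (2R,3R)-7-bromo-3-[(tert-butyldimethylsilyloxy)methyl]-5-methoxy-2-[3-methoxy-4,5-bis(methoxymethoxy)phenyl]-2,3-dihydro-1,4-benzodioxine | COc1cc([C@H]2Oc3cc(Br)cc(OC)c3O[C@@H]2CO[Si](C)(C)C(C)(C)C)cc(OCOC)c1OCOC
F5 | step 7 | (2R,3R)-3-(hydroxymethyl)-5-methoxy-2-[3-methoxy-4,5-bis(methoxymethoxy)phenyl]-2,3-dihydro-1,4-benzodioxine-7-carbaldehyde | COc1cc([C@H]2Oc3cc(C=O)cc(OC)c3O[C@@H]2CO)cc(OCOC)c1OCOC
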